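A direct plan would acylate the aryllithium from the prenylated bis‑MOM ether A1 with the (R)‑α‑silyloxy Weinreb amide A2, unmask the α‑hydroxydihydrochalcone A3, close ring C at O1–C2 by Ag2O oxidation of the ring B phenol to the para‑quinone methide A4, and cleave the 5‑O‑methyl ether of the resulting dihydroflavonol A5 with MgI2.
Weak point (a), the oxidative O1–C2 ring closure: the oxidant would meet a free, prenylated resorcinol ring; A4 could tautomerise through the acidic C3–H and erase the only purchased stereocenter; C2 would be left to equilibrate.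
Weak point (b), the closing demethylation: a Lewis acidic iodide at reflux would act on the finished molecule, with its ortho‑prenyl phenol (chroman formation) and two epimerisable centers.
Weak point (c), the run‑up: about half of the operations (MOM protections, silylation, Weinreb amide formation, global acidolysis, demethylation) would build no skeletal bond, and the acidolysis would again endanger the prenyl phenol.

**Retrosynthetic overview**
Ring C of the target (O1, C2, C3, C4) is the reduced form of a flat γ‑pyranone, and its two stereocenters, C2 and C3, are the carbons of that ring's former C2=C3 bond; the route therefore never closes ring C but dearomatises it.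
Key disconnections: C2–C1' and C3–O, both made in one operation on the achiral 8‑prenylchromone 8 by rhodium‑catalysed enantioselective conjugate arylation with the ring B arylzinc, silyl trapping and Rubottom oxidation; C2 is set by the ligand, C3 by C2.
The C8–prenyl bond is made earlier, on the robust chromone, by a para‑Claisen–Cope relay from O5, so the 8‑regiochemistry needs no O‑methyl ether at C5.
Ring order: rings A and C come fused in 5,7‑dihydroxychromone and ring B is attached last; no quinone methide, ether cleavage or acid touches the finished dihydroflavonol, since all masks are silyl ethers removed by buffered fluoride.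
Key step: step 6

Assumption: 5,7‑dihydroxychromone is taken as commercial, and the rhodium/(S)‑BINAP catalyst is assumed to attack the chromone face it attacks in cyclic enones and 4‑quinolones; if the sense were opposite, (R)‑BINAP would be used.

Step 1
Reactants: 1 5,7‑dihydroxy‑4H‑chromen‑4‑one
Product: 2 5‑hydroxy‑7‑[(triisopropylsilyl)oxy]‑4H‑chromen‑4‑one
Conditions: TIPSCl (1.05 equiv), imidazole, DMF, 0 °C to rt
Reagents that add atoms: triisopropylsilyl chloride (TIPSCl), CC(C)[Si](Cl)(C(C)C)C(C)C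
Why: Imidazole‑promoted O‑silylation should take the more acidic, free 7‑OH, while the 5‑OH stays locked in its hydrogen bond to the C4 carbonyl.

Step 2
Reactants: 2 5‑hydroxy‑7‑[(triisopropylsilyl)oxy]‑4H‑chromen‑4‑one; 3 3‑methylbut‑2‑en‑1‑ol (prenol)
Product: 4 5‑[(3‑methylbut‑2‑en‑1‑yl)oxy]‑7‑[(triisopropylsilyl)oxy]‑4H‑chromen‑4‑one
Conditions: PPh3, DIAD, THF, 0 °C to rt
Reagents that add atoms: none
Why: Mitsunobu etherification should alkylate the chelated but acidic 5‑OH at the primary carbon of the prenyloxyphosphonium ion (SN2) under neutral conditions that leave the aryl silyl ether alone.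

Step 3
Reactants: 4 5‑[(3‑methylbut‑2‑en‑1‑yl)oxy]‑7‑[(triisopropylsilyl)oxy]‑4H‑chromen‑4‑one
Product: 7 5‑hydroxy‑8‑(3‑methylbut‑2‑en‑1‑yl)‑7‑[(triisopropylsilyl)oxy]‑4H‑chromen‑4‑one, via C6 dienone 5 (not isolated), via C8 dienone 6 (not isolated)
Conditions: Eu(fod)3 (10 mol %), CHCl3, 60 °C, sealed tube
Reagents that add atoms: none
Why: Para‑Claisen–Cope relay: the trivalent europium Lewis acid tris(6,6,7,7,8,8,8‑heptafluoro‑2,2‑dimethyl‑3,5‑octanedionato)europium, bound between the C4 carbonyl and O5, should accelerate the aromatic Claisen [3,3] shift to C6 (dienone 5, 1,1‑dimethylallyl group) and the Cope [3,3] shift to C8 (dienone 6), whose enolisation restores the arene with a linear prenyl group that can only sit at C8, para to O5.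

Step 4
Reactants: 7 5‑hydroxy‑8‑(3‑methylbut‑2‑en‑1‑yl)‑7‑[(triisopropylsilyl)oxy]‑4H‑chromen‑4‑one
Product: 8 5‑[(tert‑butyldimethylsilyl)oxy]‑8‑(3‑methylbut‑2‑en‑1‑yl)‑7‑[(triisopropylsilyl)oxy]‑4H‑chromen‑4‑one
Conditions: TBSOTf, 2,6‑lutidine, CH2Cl2, 0 °C to rt
Reagents that add atoms: tert‑butyldimethylsilyl trifluoromethanesulfonate (TBSOTf), CC(C)(C)[Si](C)(C)OS(=O)(=O)C(F)(F)F
Why: Silylation with a silyl triflate and a hindered base should overcome the hydrogen bond of the 5‑OH and remove the last acidic proton before the organometallic step.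

Step 5
Reactants: 9 4‑bromo‑2‑methoxyphenol
Product: 10 (4‑bromo‑2‑methoxyphenoxy)(tert‑butyl)dimethylsilane
Conditions: TBSCl, imidazole, CH2Cl2, rt
Reagents that add atoms: tert‑butyldimethylsilyl chloride (TBSCl), CC(C)(C)[Si](C)(C)Cl
Why: Imidazole‑promoted O‑silylation masks the ring B phenol with a group that tolerates bromine–lithium exchange and leaves with fluoride at the end.

Step 6
Reactants: 10 (4‑bromo‑2‑methoxyphenoxy)(tert‑butyl)dimethylsilane; 8 5‑[(tert‑butyldimethylsilyl)oxy]‑8‑(3‑methylbut‑2‑en‑1‑yl)‑7‑[(triisopropylsilyl)oxy]‑4H‑chromen‑4‑one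
Product: 15 (2R,3R)‑5‑[(tert‑butyldimethylsilyl)oxy]‑2‑{4‑[(tert‑butyldimethylsilyl)oxy]‑3‑methoxyphenyl}‑3‑hydroxy‑8‑(3‑methylbut‑2‑en‑1‑yl)‑7‑[(triisopropylsilyl)oxy]‑2,3‑dihydro‑4H‑chromen‑4‑one, via aryllithium 11 (not isolated), via arylzinc chloride 12 (not isolated), via enol silane 13 (not isolated), via silyloxy epoxide 14 (not isolated)
Conditions: 10 (3 equiv), n‑BuLi, THF, −78 °C; ZnCl2, −78 to 0 °C; then 8, [RhCl((S)‑binap)]2 (7.5 mol % Rh), Me3SiCl (3 equiv), THF, 20 °C; cold aq. NaHCO3, pentane, concentration; then dimethyldioxirane (DMDO, 1.05 equiv), acetone/CH2Cl2, −78 to −40 °C; 10 % aq. citric acid, THF, 0 °C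
Reagents that add atoms: dimethyldioxirane (DMDO), CC1(C)OO1
Why: Aryl transfer from zinc to monovalent rhodium, face‑selective insertion of the chromone C2=C3 bond into the Rh–aryl bond and silylation of the oxa‑π‑allyl rhodium by Me3SiCl should give enol silane 13, which cannot open ring C by retro‑oxa‑Michael reaction; DMDO then epoxidises 13 and silyloxy epoxide 14 collapses to the α‑hydroxy ketone on mild acidic work‑up (Rubottom oxidation). The closest known reaction types are the rhodium/BINAP‑catalysed asymmetric 1,4‑addition of arylzinc chlorides with Me3SiCl to 4‑quinolones and 2,3‑dihydro‑4‑pyridones, the rhodium‑catalysed asymmetric conjugate arylation of chromones with arylboronic acids, and the DMDO oxidation of flavanone enol derivatives to trans‑3‑hydroxyflavanones. No ring of the target is closed: ring C enters as the flat γ‑pyranone and is dearomatised as the C2–C1' and C3–O bonds form, and the only ring closed, the oxirane of 14, arises by concerted oxygen transfer to C3=C4 and is opened again. C2 is set by the (S)‑BINAP ligand (2S in 13), and C3 by C2, because the oxidant approaches the enol silane anti to the C2 aryl group, giving the 2,3‑trans (2R,3R) isomer, which is also the more stable one with both substituents equatorial. The step needs 1,4‑ and not 1,2‑addition, secured because arylzinc chlorides do not add to the carbonyl without rhodium, and oxidation of the enol silane in preference to the prenyl alkene and the electron‑rich rings, secured by the far higher nucleophilicity of a silyl enol ether towards one equivalent of DMDO at −78 °C.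

Step 7
Reactants: 15 (2R,3R)‑5‑[(tert‑butyldimethylsilyl)oxy]‑2‑{4‑[(tert‑butyldimethylsilyl)oxy]‑3‑methoxyphenyl}‑3‑hydroxy‑8‑(3‑methylbut‑2‑en‑1‑yl)‑7‑[(triisopropylsilyl)oxy]‑2,3‑dihydro‑4H‑chromen‑4‑one
Product: 16 (2R,3R)‑3,5,7‑trihydroxy‑2‑(4‑hydroxy‑3‑methoxyphenyl)‑8‑(3‑methylbut‑2‑en‑1‑yl)‑2,3‑dihydro‑4H‑chromen‑4‑one (target)
Conditions: TBAF, AcOH (1:1, 3.3 equiv each), THF, 0 °C to rt; pH 6 phosphate buffer
Reagents that add atoms: none
Why: Fluoride‑induced cleavage of the three aryl silyl ethers, buffered by acetic acid so that neither C3 (enolisation) nor C2 (opening of ring C through the 4'‑phenoxide) should be disturbed, and with no acid strong enough to cyclise the ortho‑prenyl phenol.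

**Compound list**

1 | 5,7‑dihydroxy‑4H‑chromen‑4‑one (5,7‑dihydroxychromone) | O=c1ccoc2cc(O)cc(O)c12 | starting material
2 | 5‑hydroxy‑7‑[(triisopropylsilyl)oxy]‑4H‑chromen‑4‑one | O=c1ccoc2cc(O[Si](C(C)C)(C(C)C)C(C)C)cc(O)c12 | intermediate
3 | 3‑methylbut‑2‑en‑1‑ol (prenol) | CC(C)=CCO | starting material
4 | 5‑[(3‑methylbut‑2‑en‑1‑yl)oxy]‑7‑[(triisopropylsilyl)oxy]‑4H‑chromen‑4‑one | O=c1ccoc2cc(O[Si](C(C)C)(C(C)C)C(C)C)cc(OCC=C(C)C)c12 | intermediate
5 | 6‑(2‑methylbut‑3‑en‑2‑yl)‑7‑[(triisopropylsilyl)oxy]‑4H‑chromene‑4,5(6H)‑dione (C6 dienone, racemic at C6) | O=C1C=COC2=C1C(=O)C(C(C)(C)C=C)C(O[Si](C(C)C)(C(C)C)C(C)C)=C2 | intermediate (not isolated)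
6 | 8‑(3‑methylbut‑2‑en‑1‑yl)‑7‑[(triisopropylsilyl)oxy]‑4H‑chromene‑4,5(8H)‑dione (C8 dienone, racemic at C8) | O=C1C=COC2=C1C(=O)C=C(O[Si](C(C)C)(C(C)C)C(C)C)C2CC=C(C)C | intermediate (not isolated)
7 | 5‑hydroxy‑8‑(3‑methylbut‑2‑en‑1‑yl)‑7‑[(triisopropylsilyl)oxy]‑4H‑chromen‑4‑one | O=c1ccoc2c(CC=C(C)C)c(O[Si](C(C)C)(C(C)C)C(C)C)cc(O)c12 | intermediate
8 | 5‑[(tert‑butyldimethylsilyl)oxy]‑8‑(3‑methylbut‑2‑en‑1‑yl)‑7‑[(triisopropylsilyl)oxy]‑4H‑chromen‑4‑one | O=c1ccoc2c(CC=C(C)C)c(O[Si](C(C)C)(C(C)C)C(C)C)cc(O[Si](C)(C)C(C)(C)C)c12 | intermediate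
9 | 4‑bromo‑2‑methoxyphenol | COc1cc(Br)ccc1O | starting material
10 | (4‑bromo‑2‑methoxyphenoxy)(tert‑butyl)dimethylsilane | COc1cc(Br)ccc1O[Si](C)(C)C(C)(C)C | intermediate
11 | {4‑[(tert‑butyldimethylsilyl)oxy]‑3‑methoxyphenyl}lithium | [Li]c1ccc(O[Si](C)(C)C(C)(C)C)c(OC)c1 | intermediate (not isolated)
12 | {4‑[(tert‑butyldimethylsilyl)oxy]‑3‑methoxyphenyl}zinc chloride | Cl[Zn]c1ccc(O[Si](C)(C)C(C)(C)C)c(OC)c1 | intermediate (not isolated)
13 | (2S)‑5‑[(tert‑butyldimethylsilyl)oxy]‑2‑{4‑[(tert‑butyldimethylsilyl)oxy]‑3‑methoxyphenyl}‑8‑(3‑methylbut‑2‑en‑1‑yl)‑7‑[(triisopropylsilyl)oxy]‑4‑[(trimethylsilyl)oxy]‑2H‑chromene (enol silane; same spatial arrangement at C2 as in 15, the descriptor differs only through the CIP priorities) | COc1cc([C@H]2Oc3c(CC=C(C)C)c(O[Si](C(C)C)(C(C)C)C(C)C)cc(O[Si](C)(C)C(C)(C)C)c3C(O[Si](C)(C)C)=C2)ccc1O[Si](C)(C)C(C)(C)C | intermediate (not isolated)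
14 | 3,4‑epoxide of 13 (trimethylsilyloxy oxirane fused at C3–C4, oxirane oxygen anti to the C2 aryl group) | COc1cc([C@H]2Oc3c(CC=C(C)C)c(O[Si](C(C)C)(C(C)C)C(C)C)cc(O[Si](C)(C)C(C)(C)C)c3[C@]4(O[Si](C)(C)C)O[C@H]24)ccc1O[Si](C)(C)C(C)(C)C | intermediate (not isolated)
15 | (2R,3R)‑5‑[(tert‑butyldimethylsilyl)oxy]‑2‑{4‑[(tert‑butyldimethylsilyl)oxy]‑3‑methoxyphenyl}‑3‑hydroxy‑8‑(3‑methylbut‑2‑en‑1‑yl)‑7‑[(triisopropylsilyl)oxy]‑2,3‑dihydro‑4H‑chromen‑4‑one | COc1cc([C@H]2Oc3c(CC=C(C)C)c(O[Si](C(C)C)(C(C)C)C(C)C)cc(O[Si](C)(C)C(C)(C)C)c3C(=O)[C@@H]2O)ccc1O[Si](C)(C)C(C)(C)C | intermediate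
16 | (2R,3R)‑3,5,7‑trihydroxy‑2‑(4‑hydroxy‑3‑methoxyphenyl)‑8‑(3‑methylbut‑2‑en‑1‑yl)‑2,3‑dihydro‑4H‑chromen‑4‑one | COc1cc([C@H]2Oc3c(CC=C(C)C)c(O)cc(O)c3C(=O)[C@@H]2O)ccc1O | target

**Step count and risks**

Total step count: 7. Longest linear sequence: 6 steps (1 → 2 → 4 → 7 → 8 → 15 → 16).

Steps most likely to fail:

Step 6 (key step). The aryl transfer to the electron‑rich chromone, whose carbonyl is flanked by a peri silyloxy group, may be slow or poorly face‑selective. The enol silane may hydrolyse before oxidation, or the prenyl alkene may be epoxidised in competition. The fallback separates the two events and changes both reagents. It sets out from 10 and 8. Bromine–lithium exchange of 10 and borylation (n‑BuLi, B(Oi‑Pr)3, then aq. NH4Cl) would give {4‑[(tert‑butyldimethylsilyl)oxy]‑3‑methoxyphenyl}boronic acid F1. Its rhodium‑catalysed asymmetric 1,4‑addition to 8 with protic turnover ([Rh(OH)(cod)]2, (S)‑BINAP‑type bisphosphine, toluene/H2O) would give the (2S)‑flavanone F2. Deprotonation with LiHMDS at −78 °C would give the lithium enolate F3. Hydroxylation anti to the aryl group with 2‑(phenylsulfonyl)‑3‑phenyloxaziridine, an oxidant that does not epoxidise isolated alkenes, would return to the route at 15.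

Step 3. Dienone 5 may enolise before the Cope shift, which would leave a 1,1‑dimethylallyl group at C6, or the bulky silyl ether beside C8 may retard the second shift. The fallback delivers the prenyl group from O7 by a single ortho‑Claisen shift of a tertiary allyl ether. It sets out from 1. O7‑alkylation with 3‑chloro‑3‑methylbut‑1‑yne (K2CO3, KI, CuI cat., acetone) would give 5‑hydroxy‑7‑[(2‑methylbut‑3‑yn‑2‑yl)oxy]‑4H‑chromen‑4‑one F4. Semihydrogenation (H2, Pd/CaCO3 poisoned with Pb(OAc)2, quinoline) would give 5‑hydroxy‑7‑[(2‑methylbut‑3‑en‑2‑yl)oxy]‑4H‑chromen‑4‑one F5. A thermal [3,3] shift (N,N‑diethylaniline, 120 °C) would give 5,7‑dihydroxy‑8‑(3‑methylbut‑2‑en‑1‑yl)‑4H‑chromen‑4‑one F6; C8 should be favoured by the bond fixation of the benzopyranone, and any C6 isomer would be separated. Selective 7‑O‑silylation as in step 1 would return to the route at 7.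

Step 4. Silylation of the hydrogen‑bonded phenol may be incomplete, or the peri silyl ether may be lost on purification or during the arylation. In the fallback O5 stays free through the arylation and is silylated together with the enol. It sets out from 7. The protic rhodium‑catalysed addition of boronic acid F1, which tolerates a free phenol, would give the (2S)‑5‑hydroxyflavanone F7. Me3SiOTf/Et3N would silylate phenol and ketone in one operation to the bis(trimethylsilyl) enol silane F8. DMDO oxidation through the silyloxy epoxide F9 and mild acidic work‑up would give the (2R,3R)‑3,5‑dihydroxy compound F10. The conditions of step 7 would convert F10 into 16, where the fallback rejoins the route.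

**Further compounds**

F1 | step 6 | {4‑[(tert‑butyldimethylsilyl)oxy]‑3‑methoxyphenyl}boronic acid | COc1cc(B(O)O)ccc1O[Si](C)(C)C(C)(C)C
F2 | step 6 | (2S)‑5‑[(tert‑butyldimethylsilyl)oxy]‑2‑{4‑[(tert‑butyldimethylsilyl)oxy]‑3‑methoxyphenyl}‑8‑(3‑methylbut‑2‑en‑1‑yl)‑7‑[(triisopropylsilyl)oxy]‑2,3‑dihydro‑4H‑chromen‑4‑one | COc1cc([C@H]2Oc3c(CC=C(C)C)c(O[Si](C(C)C)(C(C)C)C(C)C)cc(O[Si](C)(C)C(C)(C)C)c3C(=O)C2)ccc1O[Si](C)(C)C(C)(C)C
F3 | step 6 | lithium enolate of F2 (lithium (2S)‑2‑aryl‑2H‑chromen‑4‑olate) | COc1cc([C@H]2Oc3c(CC=C(C)C)c(O[Si](C(C)C)(C(C)C)C(C)C)cc(O[Si](C)(C)C(C)(C)C)c3C(O[Li])=C2)ccc1O[Si](C)(C)C(C)(C)C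
F4 | step 3 | 5‑hydroxy‑7‑[(2‑methylbut‑3‑yn‑2‑yl)oxy]‑4H‑chromen‑4‑one | O=c1ccoc2cc(OC(C)(C)C#C)cc(O)c12
F5 | step 3 | 5‑hydroxy‑7‑[(2‑methylbut‑3‑en‑2‑yl)oxy]‑4H‑chromen‑4‑one | O=c1ccoc2cc(OC(C)(C)C=C)cc(O)c12
F6 | step 3 | 5,7‑dihydroxy‑8‑(3‑methylbut‑2‑en‑1‑yl)‑4H‑chromen‑4‑one | O=c1ccoc2c(CC=C(C)C)c(O)cc(O)c12
F7 | step 4 | (2S)‑2‑{4‑[(tert‑butyldimethylsilyl)oxy]‑3‑methoxyphenyl}‑5‑hydroxy‑8‑(3‑methylbut‑2‑en‑1‑yl)‑7‑[(triisopropylsilyl)oxy]‑2,3‑dihydro‑4H‑chromen‑4‑one | COc1cc([C@H]2Oc3c(CC=C(C)C)c(O[Si](C(C)C)(C(C)C)C(C)C)cc(O)c3C(=O)C2)ccc1O[Si](C)(C)C(C)(C)C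
F8 | step 4 | (2S)‑2‑{4‑[(tert‑butyldimethylsilyl)oxy]‑3‑methoxyphenyl}‑8‑(3‑methylbut‑2‑en‑1‑yl)‑7‑[(triisopropylsilyl)oxy]‑4,5‑bis[(trimethylsilyl)oxy]‑2H‑chromene | COc1cc([C@H]2Oc3c(CC=C(C)C)c(O[Si](C(C)C)(C(C)C)C(C)C)cc(O[Si](C)(C)C)c3C(O[Si](C)(C)C)=C2)ccc1O[Si](C)(C)C(C)(C)C
F9 | step 4 | 3,4‑epoxide of F8 (oxirane oxygen anti to the C2 aryl group) | COc1cc([C@H]2Oc3c(CC=C(C)C)c(O[Si](C(C)C)(C(C)C)C(C)C)cc(O[Si](C)(C)C)c3[C@]4(O[Si](C)(C)C)O[C@H]24)ccc1O[Si](C)(C)C(C)(C)C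
F10 | step 4 | (2R,3R)‑2‑{4‑[(tert‑butyldimethylsilyl)oxy]‑3‑methoxyphenyl}‑3,5‑dihydroxy‑8‑(3‑methylbut‑2‑en‑1‑yl)‑7‑[(triisopropylsilyl)oxy]‑2,3‑dihydro‑4H‑chromen‑4‑one | COc1cc([C@H]2Oc3c(CC=C(C)C)c(O[Si](C(C)C)(C(C)C)C(C)C)cc(O)c3C(=O)[C@@H]2O)ccc1O[Si](C)(C)C(C)(C)C
A1 | direct plan | 5‑methoxy‑1,3‑bis(methoxymethoxy)‑2‑(3‑methylbut‑2‑en‑1‑yl)benzene | COCOc1cc(OC)cc(OCOC)c1CC=C(C)C
A2 | direct plan | (2R)‑2‑[(tert‑butyldimethylsilyl)oxy]‑N‑methoxy‑3‑[3‑methoxy‑4‑(methoxymethoxy)phenyl]‑N‑methylpropanamide | CON(C)C(=O)[C@H](O[Si](C)(C)C(C)(C)C)Cc1ccc(OCOC)c(OC)c1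
A3 | direct plan | (2R)‑1‑[2,4‑dihydroxy‑6‑methoxy‑3‑(3‑methylbut‑2‑en‑1‑yl)phenyl]‑2‑hydroxy‑3‑(4‑hydroxy‑3‑methoxyphenyl)propan‑1‑one | COc1cc(O)c(CC=C(C)C)c(O)c1C(=O)[C@H](O)Cc1ccc(O)c(OC)c1
A4 | direct plan | 4‑[(2R)‑3‑[2,4‑dihydroxy‑6‑methoxy‑3‑(3‑methylbut‑2‑en‑1‑yl)phenyl]‑2‑hydroxy‑3‑oxopropylidene]‑2‑methoxycyclohexa‑2,5‑dien‑1‑one (para‑quinone methide) | COc1cc(O)c(CC=C(C)C)c(O)c1C(=O)[C@H](O)C=C1C=CC(=O)C(OC)=C1
A5 | direct plan | (2R,3R)‑3,7‑dihydroxy‑2‑(4‑hydroxy‑3‑methoxyphenyl)‑5‑methoxy‑8‑(3‑methylbut‑2‑en‑1‑yl)‑2,3‑dihydro‑4H‑chromen‑4‑one | COc1cc([C@H]2Oc3c(CC=C(C)C)c(O)cc(OC)c3C(=O)[C@@H]2O)ccc1O
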